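Slowness is the help here, so freeze what moves slowly: after 2.50 h the left-handed substrate of the eta run still reads 94.2% of its charge, and you want a quick number for the flask at 80 min, earlier than that reading.

| flask | left-handed substrate | right-handed substrate | reagent | free catalyst | remark | time |
|---|---|---|---|---|---|---|
| eta | 0.067 M | 0.067 M | 0.20 M | 1 mM | run made earlier |  |
| epsilon | 0.15 M | 0.15 M | 0.20 M | 1 mM | run made earlier |  |
| zeta | 0.10 M | 0.10 M | 0.20 M | 0.50 mM | run made earlier |  |
| flask | 0.10 M | 0.10 M | 0.200 M | 1.0 mM |  | 2.5 d |

- eta (time / h: left-handed product / %, right-handed product / %, left-handed substrate / %): 2.50: 2.4, 0.1, 47.1; 8.00: 6.3, 2.7, 42.6; 15.0: 8.1, 2.6, 41.9; 20.0: 8.2, 4.2, 40.4; 30.0: 9.9, 6.1, 39.1; 40.0: 10.5, 6.0, 39.3; 50.0: 10.8, 6.8, 37.9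
- epsilon (time / h: left-handed product / %, right-handed product / %, left-handed substrate / %): 6.00: 5.2, 1.7, 44.6; 15.0: 7.9, 4.8, 42.3; 20.0: 8.4, 4.2, 41.3; 30.0: 9.0, 5.2, 40.0; 40.0: 10.4, 5.7, 39.2; 50.0: 9.7, 6.1, 39.0
- zeta (time / h: left-handed product / %, right-handed product / %, left-handed substrate / %): 4.00: 2.3, 1.6, 47.3; 8.00: 3.7, 2.0, 46.7; 15.0: 5.0, 1.5, 45.0; 25.0: 5.3, 2.8, 44.0; 50.0: 6.9, 4.5, 41.9

(scatter of a reading: 0.5 percentage points)

- free catalyst is single-handed; left-handed substrate and right-handed substrate are mirror images of each other, charged as a racemate, each of them at the stated concentration
- an excess is the difference of the two amounts in percent of their sum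
- an excess is below zero if the other one leads

- excess of left-handed product over right-handed product in the product at 80 min
- excess of left-handed product over right-handed product in the product at 2.5 d
- part of the left-handed substrate and right-handed substrate charged together that has reacted at 2.5 d

Set [left-handed substrate] = [right-handed substrate], both at charge, and assume that both products are made on the same catalyst with the same reagent. The other factors of the two rates then cancel, and the selectivity factor s stays:

rate of left-handed product / rate of right-handed product = s · [left-handed substrate] / [right-handed substrate] ≈ s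

Don't read s from one pair, since a right-handed 0.1% drowns in a scatter of 0.5 percentage points. Pool the 5 pairs up to 8.00 h from the eta, epsilon and zeta runs:

s = Σ left-handed product / Σ right-handed product = 2.46

(s − 1) / (s + 1) = 42.1%

Carry this value, read from scattered readings, as the excess of product made from a frozen racemate, the early excess. It is my number for 80 min. Don't stretch it: pooled at 50.0 h, the same runs read 22.3%.

The forecast says 32%, 22% and 18%, and takes its ratio from the plateaus: "Burst plateaus are about 8.2% left-handed and 4.1% right-handed, a ratio near 2." We differ on the early excess, 42.1% against 32%. For the two late numbers I have nothing better than the forecast's.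

The flask gives 40.4%, 20.0% and 17.0%. The early excess stands 1.7 points above the first, the forecast 8.4 points below it, and its late two fall within their margins.

    reagent + free catalyst + left-handed substrate → free catalyst + left-handed product (k = 0.0360 M⁻² s⁻¹)
    reagent + free catalyst + right-handed substrate → free catalyst + right-handed product (k = 0.0150 M⁻² s⁻¹)
    reagent + free catalyst → spent catalyst A (k = 7.10 × 10⁻⁵ M⁻¹ s⁻¹)
    2 free catalyst → spent catalyst B (k = 0.0130 M⁻¹ s⁻¹)
    left-handed product ⇌ right-handed product (k = 1.90 × 10⁻⁶ s⁻¹)

Compare two times in the flask: the step from right-handed substrate to right-handed product has half of its turnover up to 2.5 d behind it by 0.346 d, while left-handed product turns into right-handed product with a half-life, by the forward rate alone, of 4.2 d, 12.1 times longer. Against that half-life 80 min is short, and there the flask stands at 40.4%; at 2.5 d it stands at 20.0%. Now charge the neighbour flask with 0.400 mM of free catalyst: s holds no catalyst, so the early excess again gives 42.1% at 80 min. The computed neighbour gives 40.6%.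

The numbers in the tables come from a simulation with made-up constants, noise included.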